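The ratio of charge to what remains is the inverse of the share left in a flask, so I follow its logarithm.

| flask | substrate | product | time |
|---|---|---|---|
| south | 0.250 M |  |  |
| north | 0.750 M |  |  |
| north-west | 0.250 M | 0.250 M | 41 h |

| south run: time / h | south run: [substrate] / M | north run: time / h | north run: [substrate] / M |
|---|---|---|---|
| 1.6 | 0.2306 | 1.6 | 0.6903 |
| 2.6 | 0.2168 | 2.6 | 0.6560 |
| 4.1 | 0.2028 | 4.1 | 0.6061 |
| 6.5 | 0.1820 | 6.5 | 0.5426 |
| 10 | 0.1556 | 10 | 0.4531 |
| 16 | 0.1166 | 16 | 0.3443 |
| 26 | 0.0735 | 26 | 0.2128 |
| 41 | 0.0364 | 41 | 0.1020 |

(readings scatter by 0.002 M)

- the exponent of [substrate] in the starting rate at the charge of the south run (at the point where two percent of the substrate have become product) (one fixed amount of product, the same in the runs compared)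
- substrate in the north-west run at 41 h, as a share of the substrate charged

- Overall: substrate -> product.
- Constant volume, constant temperature.
- An order is taken over about fifteen percent of the charge, up and down.

For a first-order loss, [substrate] equals the charge times the exponential of minus a single number. That number folds rate constant and time together. The south run gives a decay number, the natural logarithm of charge over [substrate] at 41 h, of 1.93. The north run, with a charge 3.00 times larger, gives 2.00, barely higher, so I reckon an exponent of 1.03.

Is one number enough? Not quite. Per hour up to 4.1 h, the south readings give 0.0510 /h and the north readings 0.0520 /h, both higher than the 0.0471 /h of the whole south run. The number also counts substrate lost, not product made. Still, the north-west flask has the south charge of substrate, so I commit to the south number and a share of 14.6 %, assuming that its 0.250 M of product leaves that number as it is.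

The forecast says 15 % and 1.02, holding that “late decay does not depend on how much product is present”; my share is lower and my exponent higher.

The north-west flask keeps 13.8 % of its substrate at 41 h, and the exponent at the south charge comes to 0.64.

    substrate ⇌ intermediate (0.04860 /h, 0.03391 /h)
    intermediate → product (0.3211 /h)
    substrate → product (0.004680 /h)

The decay number of the north-west flask is 1.98, above the south number, and one scatter of the last south reading moves that south number by 0.0549. Where each run has made the same small amount of product, the north run's rate is 2.0 times the south run's. Put to the north run, its decay number reckons half of the substrate gone at 14.2 h, while the product made reaches half of the charge at 17.2 h.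

Readings and results are simulated for substances that don't exist, and the scatter is random.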